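Past the first readings the target does not pile up in these runs. The proposed steps make it from electrophile and nucleophile, with acid set free, and spend it on a second electrophile to give side product. In the zeta run it reads 7.5% at 1.00 min and 7.5% at 6.00 min, while the electrophile falls from 70.2% to 12.4%.

| flask | electrophile | nucleophile | remark | time |
|---|---|---|---|---|
| eta | 0.10 M | 1.3 equiv | run made earlier |  |
| zeta | 0.10 M | 3 equiv | run made earlier |  |
| epsilon | 0.20 M | 2 equiv | run made earlier |  |
| flask | 0.10 M | 2.00 equiv |  | 10 min |

| run | time / min | electrophile / % | target / % |
|---|---|---|---|
| eta | 0.333 | 95.6 | 2.5 |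
| eta | 1.00 | 86.0 | 2.9 |
| eta | 1.50 | 79.9 | 3.2 |
| eta | 2.50 | 67.8 | 2.3 |
| eta | 4.00 | 54.2 | 2.9 |
| eta | 5.00 | 47.6 | 3.3 |
| eta | 6.00 | 42.4 | 2.9 |
| zeta | 0.333 | 90.0 | 4.6 |
| zeta | 1.00 | 70.2 | 7.5 |
| zeta | 1.50 | 58.3 | 7.3 |
| zeta | 2.50 | 40.1 | 6.6 |
| zeta | 4.00 | 23.1 | 6.9 |
| zeta | 5.00 | 17.4 | 6.4 |
| zeta | 6.00 | 12.4 | 7.5 |
| epsilon | 0.500 | 79.1 | 4.5 |
| epsilon | 1.50 | 48.2 | 4.7 |
| epsilon | 3.00 | 26.1 | 3.8 |
| epsilon | 4.00 | 17.7 | 4.3 |
| epsilon | 6.00 | 8.9 | 4.1 |

(standard deviation of a reading: 0.5 percentage points)

- percent here means electrophile units held: one side product counts as two
- steps that have been proposed: acid set free -> by-product carried off; electrophile + target -> side product; electrophile + nucleophile -> acid set free + target; nucleophile + acid set free <-> protonated nucleophile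
- the earlier runs do not show how much of nucleophile is bound; that part of a forecast is a guess

- part of the electrophile that has reacted at 10 min
- share of the unused nucleophile that is free and not bound as protonated nucleophile, at 10 min

By that last zeta reading far more electrophile has reacted than target stands, so I treat the target as a steady intermediate and let each nucleophile spent take two electrophiles. I then write the electrophile's fall as k × electrophile × nucleophile, the second-order law for unequal charges, counting bound nucleophile as free. The ratio of nucleophile to electrophile grows as exp(k × excess × time), the excess being the nucleophile charge less half the electrophile charge. The epsilon run, with 8.9% left at 6.00 min, gives k = 1.20 /M/min, which puts the flask at 87.1% reacted at 10 min. That single reading is the weak link, so I add the last readings of eta and zeta, 1.27 /M/min and 1.29 /M/min. The mean of the three is 1.25 /M/min, my pairing constant, the electrophile's fractional loss per minute per unit of nucleophile concentration, and it gives 88.1% for the flask, which I commit to.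

The forecast says 86.5%, a little under mine, and 85% for the free share, of which it says “it is a guess”.

The flask gives 88.3% reacted and 79.1% free, so the forecast and the flask part on the free share.

    acid set free → by-product carried off (k = 0.270 /min)
    electrophile + target → side product (k = 25.0 /M/min)
    electrophile + nucleophile → acid set free + target (k = 0.760 /M/min)
    nucleophile + acid set free ⇌ protonated nucleophile, settled at all times (K = 56.0 /M)

In the flask, electrophile fell from 79.3% at 1.00 min to 11.7% at 10.0 min while side product rose to 84.4%, and at that last time protonated nucleophile stood at 0.0322 M against 0.00919 M of by-product carried off. The 12% of electrophile left in the flask returns a pairing constant of 1.26 /M/min. For the neighbour charged with 0.025 M, my pairing constant gives 44.4% reacted at 10 min, and that neighbour stands at 46.2%, holding 53.8% electrophile and 41.1% side product.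

The runs were generated by integration from invented constants; the scatter is artificial.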